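**Assumption:** the (R,R) descriptors in the SMILES correspond to the trans-2-aryl-3-hydroxymethyl-1,4-benzodioxane, with the oxygen para to the flavone on the CH2OH-bearing carbon; compounds 1, 2, 4, 5, 7, 12 and 14 are taken as catalogue materials.

Benzodioxane numbering used throughout: C-2 = aryl-bearing carbon, C-3 = CH2O-bearing carbon, C-5 = OMe, C-7 = carbonyl-bearing carbon.

## Retrosynthetic overview

1. Palstatin ⇐ bis-benzyl ether 15 by hydrogenolysis.
2. γ-Pyrone ring (last ring formed): hetero-[4+2] cycloaddition of an aroylketene, unmasked thermally from β-keto ester 13, with unprotected phloroglucinol; 13 ⇐ ester 11 by Claisen condensation.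
3. Dioxane ring: benzylic O–C-2 bond by acid-equilibrated closure of phenol-diol 10, with trans set by C-3; 10 ⇐ aryl lactone 8 + aryllithium from 3, then NaBH4.
4. C-3 stereocentre: Mitsunobu inversion of (S)-hydroxy ester 6, made from methyl (S)-glycidate, by the 4-OH of catechol ester 7.
5. Ring order: temporary lactone → 1,4-benzodioxane → γ-pyrone.

## Route

**Step 1**
Reactants: 1, 4-bromo-2,6-dimethoxyphenol; 2, benzyl bromide
Product: 3, 2-(benzyloxy)-5-bromo-1,3-dimethoxybenzene
Conditions: BnBr, K2CO3, DMF, 60 °C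
Reagents that add atoms: benzyl bromide, BrCc1ccccc1
Why: Williamson etherification of the phenoxide with a reactive benzylic halide; no stereocentre involved.

**Step 2**
Reactants: 4, methyl (2S)-oxirane-2-carboxylate (methyl (S)-glycidate); 5, benzyl alcohol
Product: 6, methyl (2S)-3-(benzyloxy)-2-hydroxypropanoate
Conditions: BnOH (3 equiv), BF3·OEt2 (10 mol %), CH2Cl2, 0 °C → rt
Reagents that add atoms: benzyl alcohol, OCc1ccccc1
Why: Lewis-acid epoxide alcoholysis occurs at the unsubstituted C-3 (C-2 is deactivated by the ester), so the C-2–O bond is never broken and the purchased (S) centre is retained.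

**Step 3**
Reactants: 7, methyl 3,4-dihydroxy-5-methoxybenzoate; 6
Product: 8, methyl (3R)-3-[(benzyloxy)methyl]-5-methoxy-2-oxo-2,3-dihydro-1,4-benzodioxine-7-carboxylate (aryl lactone)
Conditions: PPh3, DIAD, THF, 0 °C → rt; then cat. p-TsOH, PhMe, 80 °C (−MeOH)
Reagents that add atoms: none beyond reactants 6 and 7 (PPh3, DIAD and TsOH leave no atoms)
Why: Mitsunobu etherification alkylates the more acidic 4-OH (para to the ester) with clean SN2 inversion (S → R), and the neighbouring 3-OH then lactonises onto the activated α-aryloxy ester to give the six-membered aryl lactone.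

**Step 4**
Reactants: 8; 3
Product: 9, methyl (3R)-2-[4-(benzyloxy)-3,5-dimethoxyphenyl]-3-[(benzyloxy)methyl]-2-hydroxy-5-methoxy-2,3-dihydro-1,4-benzodioxine-7-carboxylate (hemiketal, C-2 anomers, in equilibrium with the open keto-phenol)
Conditions: 3, n-BuLi, THF, −78 °C; then added to 8 (1.05 equiv ArLi), THF, −78 °C; aq NH4Cl
Reagents that add atoms: the aryl group of 3, COc1cc(Br)cc(OC)c1OCc1ccccc1 (n-BuLi only performs Br/Li exchange)
Why: Aryllithium acyl addition to the phenolic lactone, far more electrophilic than the electron-rich methyl benzoate, stops at the lithium hemiketalate at −78 °C; C-3 is not touched.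

**Step 5**
Reactants: 9
Product: 10, methyl 4-{[(2R)-3-(benzyloxy)-1-[4-(benzyloxy)-3,5-dimethoxyphenyl]-1-hydroxypropan-2-yl]oxy}-3-hydroxy-5-methoxybenzoate (C-1 epimer mixture)
Conditions: NaBH4, THF–MeOH, 0 °C
Reagents that add atoms: none
Why: Borohydride reduces the ketone tautomer of the hemiketal and leaves the methyl benzoate intact; the carbinol configuration is irrelevant because it is ionised in the next step.

**Step 6**
Reactants: 10
Product: 11, methyl (2R,3R)-2-[4-(benzyloxy)-3,5-dimethoxyphenyl]-3-[(benzyloxy)methyl]-5-methoxy-2,3-dihydro-1,4-benzodioxine-7-carboxylate (trans)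
Conditions: p-TsOH·H2O (0.2 equiv), PhMe, 80 °C
Reagents that add atoms: none
Why: Acid ionises the electron-rich benzylic alcohol (SN1) and the ortho-phenol closes the dioxane reversibly, so the diequatorial trans isomer accumulates and the purchased C-3 (R) centre sets C-2 as R.

**Step 7**
Reactants: 11; 12, ethyl acetate
Product: 13, ethyl 3-[(2R,3R)-2-[4-(benzyloxy)-3,5-dimethoxyphenyl]-3-[(benzyloxy)methyl]-5-methoxy-2,3-dihydro-1,4-benzodioxin-7-yl]-3-oxopropanoate
Conditions: EtOAc (3 equiv), LiHMDS (3.2 equiv), THF, −78 °C → rt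
Reagents that add atoms: ethyl acetate, CCOC(C)=O
Why: Crossed Claisen condensation of lithio ethyl acetate with the non-enolisable aryl ester, driven by deprotonation of the β-keto ester; both stereocentres are non-acidic ether carbons.

**Step 8 (key step)**
Reactants: 13; 14, phloroglucinol (benzene-1,3,5-triol)
Product: 15, 2-[(2R,3R)-2-[4-(benzyloxy)-3,5-dimethoxyphenyl]-3-[(benzyloxy)methyl]-5-methoxy-2,3-dihydro-1,4-benzodioxin-7-yl]-5,7-dihydroxy-4H-chromen-4-one
Conditions: 14 (3 equiv), neat melt, microwave, 240 °C, 5 min, N2, no catalyst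
Reagents that add atoms: phloroglucinol, Oc1cc(O)cc(O)c1
Why: Thermal loss of EtOH unmasks the aroylketene, which undergoes a hetero-[4+2] cycloaddition (acylketene as 1-oxadiene across an enolic C=C of phloroglucinol) and aromatises by dehydration to the γ-pyrone (Mentzer-type thermal flavone synthesis); symmetric phloroglucinol removes any regiochemical issue and the ether stereocentres are not enolisable.

**Step 9**
Reactants: 15
Product: 16, palstatin, 5,7-dihydroxy-2-[(2R,3R)-2-(4-hydroxy-3,5-dimethoxyphenyl)-3-(hydroxymethyl)-5-methoxy-2,3-dihydro-1,4-benzodioxin-7-yl]-4H-chromen-4-one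
Conditions: H2 (1 atm), 10% Pd/C, THF–MeOH, rt
Reagents that add atoms: none
Why: Hydrogenolysis of the two primary benzyl ethers is much faster than cleavage of the secondary, ring-constrained benzylic C–O bond or reduction of the flavone C2=C3 bond.

## Compound list

1 | 4-bromo-2,6-dimethoxyphenol | COc1cc(Br)cc(OC)c1O | starting material
2 | benzyl bromide | BrCc1ccccc1 | starting material
3 | 2-(benzyloxy)-5-bromo-1,3-dimethoxybenzene | COc1cc(Br)cc(OC)c1OCc1ccccc1 | intermediate
4 | methyl (2S)-oxirane-2-carboxylate | COC(=O)[C@@H]1CO1 | starting material (source of chirality)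
5 | benzyl alcohol | OCc1ccccc1 | starting material
6 | methyl (2S)-3-(benzyloxy)-2-hydroxypropanoate | COC(=O)[C@@H](O)COCc1ccccc1 | intermediate
7 | methyl 3,4-dihydroxy-5-methoxybenzoate | COC(=O)c1cc(O)c(O)c(OC)c1 | starting material
8 | methyl (3R)-3-[(benzyloxy)methyl]-5-methoxy-2-oxo-2,3-dihydro-1,4-benzodioxine-7-carboxylate | COC(=O)c1cc(OC)c2O[C@H](COCc3ccccc3)C(=O)Oc2c1 | intermediate
9 | methyl (3R)-2-[4-(benzyloxy)-3,5-dimethoxyphenyl]-3-[(benzyloxy)methyl]-2-hydroxy-5-methoxy-2,3-dihydro-1,4-benzodioxine-7-carboxylate (C-2 anomers) | COC(=O)c1cc(OC)c2O[C@H](COCc3ccccc3)C(O)(c3cc(OC)c(OCc4ccccc4)c(OC)c3)Oc2c1 | intermediate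
10 | methyl 4-{[(2R)-3-(benzyloxy)-1-[4-(benzyloxy)-3,5-dimethoxyphenyl]-1-hydroxypropan-2-yl]oxy}-3-hydroxy-5-methoxybenzoate (C-1 epimers) | COC(=O)c1cc(O)c(O[C@H](COCc2ccccc2)C(O)c2cc(OC)c(OCc3ccccc3)c(OC)c2)c(OC)c1 | intermediate
11 | methyl (2R,3R)-2-[4-(benzyloxy)-3,5-dimethoxyphenyl]-3-[(benzyloxy)methyl]-5-methoxy-2,3-dihydro-1,4-benzodioxine-7-carboxylate | COC(=O)c1cc(OC)c2O[C@H](COCc3ccccc3)[C@@H](c3cc(OC)c(OCc4ccccc4)c(OC)c3)Oc2c1 | intermediate
12 | ethyl acetate | CCOC(C)=O | starting material
13 | ethyl 3-[(2R,3R)-2-[4-(benzyloxy)-3,5-dimethoxyphenyl]-3-[(benzyloxy)methyl]-5-methoxy-2,3-dihydro-1,4-benzodioxin-7-yl]-3-oxopropanoate | CCOC(=O)CC(=O)c1cc(OC)c2O[C@H](COCc3ccccc3)[C@@H](c3cc(OC)c(OCc4ccccc4)c(OC)c3)Oc2c1 | intermediate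
14 | phloroglucinol | Oc1cc(O)cc(O)c1 | starting material
15 | 2-[(2R,3R)-2-[4-(benzyloxy)-3,5-dimethoxyphenyl]-3-[(benzyloxy)methyl]-5-methoxy-2,3-dihydro-1,4-benzodioxin-7-yl]-5,7-dihydroxy-4H-chromen-4-one | O=c1cc(-c2cc(OC)c3O[C@H](COCc4ccccc4)[C@@H](c4cc(OC)c(OCc5ccccc5)c(OC)c4)Oc3c2)oc2cc(O)cc(O)c12 | intermediate
16 | palstatin | COc1cc([C@H]2Oc3cc(-c4cc(=O)c5c(O)cc(O)cc5o4)cc(OC)c3O[C@@H]2CO)cc(OC)c1O | target

## Summary

Total steps: 9.
Longest linear sequence: 8 steps (4 → 6 → 8 → 9 → 10 → 11 → 13 → 15 → 16).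

Steps most likely to fail:

1. **Step 8 (thermal ketene annulation at 240 °C).** The benzylic aryl ether could ionise and be captured by phloroglucinol, or the ketene could be over-consumed. Fallback: give up the ketene route. Hydrolyse 11 to the acid and make the acid chloride, C-acylate the LiHMDS polyanion of 2,4,6-trihydroxyacetophenone to the 1,3-diketone, and cyclodehydrate (AcOH, cat. H2SO4) to the same flavone 15.

2. **Step 3 (4-OH versus 3-OH selectivity on a hindered catechol; possible elimination of the activated hydroxy ester).** Fallback: remove the regiochemical choice by starting from methyl 3-bromo-4-hydroxy-5-methoxybenzoate, which has a single phenol. After the Mitsunobu step and aryl ketone formation and reduction, reveal the 3-oxygen from the bromide by Miyaura borylation and oxidation, then use the same acid closure. Alternatively, close the ring directly by Cu-catalysed intramolecular aryl C–O coupling.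

3. **Step 4 (double addition, enolisation of the lactone with loss of ee, or attack on the methyl benzoate).** Fallback: invert the polarity of the aryl–C-2 bond construction. Reduce 8 to the lactol (DIBAL-H, −78 °C) and introduce the aryl group by BF3·OEt2-mediated Friedel–Crafts C-arylation of the derived oxocarbenium with 2,6-dimethoxyphenol (para-selective). This gives the trans-2-aryl benzodioxane directly without an organometallic reagent.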